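Should the next flask get 1.00 equiv of reagent and 4.0 d, or must we charge more or wait longer? The recipes, the earlier runs and the questions stand here.

| flask | substrate | reagent | scavenger | free catalyst | remark | time |
|---|---|---|---|---|---|---|
| cedar | 0.40 M | 0.67 equiv | 1.5 equiv | 0.05 mol% | run made earlier |  |
| maple | 0.40 M | 1.5 equiv | 1.5 equiv | 0.05 mol% | run made earlier |  |
| alder | 0.20 M | 1 equiv | 1.5 equiv | 0.05 mol% | run made earlier |  |
| flask | 0.40 M | 1.00 equiv | 1.50 equiv | 0.05 mol% |  | 4.0 d |

| run | time / d | substrate / % | product / % |
|---|---|---|---|
| cedar | 0.500 | 78.0 | 21.4 |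
| cedar | 1.04 | 56.6 | 43.1 |
| cedar | 1.25 | 48.9 | 51.1 |
| cedar | 2.08 | 32.9 | 66.4 |
| cedar | 2.50 | 33.6 | 67.3 |
| maple | 0.500 | 77.7 | 20.9 |
| maple | 1.04 | 56.3 | 44.0 |
| maple | 1.25 | 47.9 | 51.0 |
| maple | 2.08 | 19.7 | 80.2 |
| maple | 2.50 | 9.8 | 90.5 |
| alder | 0.208 | 92.2 | 8.2 |
| alder | 0.333 | 87.9 | 12.7 |
| alder | 0.625 | 77.5 | 23.6 |
| alder | 1.25 | 55.3 | 44.8 |
| alder | 2.50 | 20.6 | 78.9 |

(scatter of a reading: 0.5 percentage points)

- the numbers in the tables scatter by 0.5 percentage points (one standard deviation)
- the earlier runs do not show how much of reagent is bound; that part of a forecast is a guess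

- part of the substrate that has reacted at 4.0 d
- share of the unused reagent that is free and not bound as idle adduct, at 4.0 d

The decision hangs on how much product a charge of reagent can buy. The cedar run stalled, with product at 66.4% after 2.08 d and 67.3% after 2.50 d, while the maple run, with more reagent and the same other charges, went further than cedar, to 90.5%. So we take reagent as the limiting reagent in cedar and divide its last product reading by its 0.67 equiv, which gives 100%. We call this the yield per equivalent, the percent of the substrate turned to product for each equivalent of reagent charged. For this flask, 1.00 equiv gives by our reckoning a ceiling of 100%.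

Time looks sufficient. Cedar and maple kept the same pace at first, with substrate at 48.9% and 47.9% after 1.25 d. Maple had 9.8% of its substrate left at 2.50 d, after losing 9.9 percentage points in the last 0.420 d, and this flask, with less reagent than maple, runs 1.50 d beyond that reading, longer than that last stretch. We therefore charge 1.00 equiv, keep 4.0 d, and expect conversion close to the ceiling. The readings give us no number for the free reagent.

The forecast gives 99.4% reacted and 50% of the unused reagent free, saying “The runs do not reveal the free share of reagent”.

The flask gives 99.9% reacted, against our ceiling of 100%, and >99.9% of the unused reagent free.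

reagent + free catalyst → catalyst intermediate A (k = 15100 L mol⁻¹ h⁻¹); catalyst intermediate A ⇌ released group + catalyst intermediate B (K = 0.263 M, k = 86.6 h⁻¹); substrate + catalyst intermediate B → catalyst intermediate C (k = 742 L mol⁻¹ h⁻¹); catalyst intermediate C ⇌ catalyst intermediate D (K = 8.20, k = 9600 h⁻¹); catalyst intermediate D → free catalyst + product (k = 89.8 h⁻¹); reagent + released group ⇌ idle adduct, settled at all times (K = 3.87 L mol⁻¹); scavenger + released group → scavenged by-product (k = 9.89 L mol⁻¹ h⁻¹) At 4.00 d this flask holds 0.122% of its substrate, 0.0755% of its reagent and 4.18 × 10⁻⁸ M of idle adduct. One more flask, with 0.400 equiv of reagent and the other charges unchanged, has a ceiling of 40.0% by the yield per equivalent. At 4.00 d that flask shows reagent at 0%, substrate at 60.0% and product at 40.0%.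

The readings come from a simulation for an exercise; noise was put on by code.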